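**Retrosynthetic overview**
- The target is a germacranolide-type butenolide; the last operations are desilylation, bis-acetylation of the C1/C3 anti-diol and release of the C13 alcohol.
- Ten-membered carbocycle (formed second, last C–C bond): C1–C10 is cut to an acyclic ynal, closed by a new exo-selective nickel/carbene reductive aldehyde–alkyne macrocyclisation that also creates C1 and the C10=C14 methylidene.
- Butenolide (formed first): γ-hydroxy ynoate plus a butynyl organocopper (C7–C8 by syn-carbocupration), iodination at C11, lactonisation; C13 then comes from a Stille hydroxymethylation.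
- C6 and C3 come from two catalytic asymmetric additions of methyl propiolate to aldehydes; the (Z)-C4=C5 alkene comes from syn-methylcupration of the first ynoate.
- Building blocks: 3-(PMB-oxy)propanol, methyl propiolate (used twice), 4-bromo-1-(trimethylsilyl)but-1-yne, (tributylstannyl)methanol.

Locants: germacrane numbering is used in the explanations (C1 and C3 bear the acetates, C4=C5 is the Z alkene carrying the C15 methyl, C6 is the lactone carbinol, C7=C11 the butenolide alkene, C12 the lactone carbonyl, C13 the CH2OH carbon, C10=C14 the methylidene).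

Assumption: (R,R)-ProPhenol/Me2Zn is taken to give the (S)-propargylic alcohol in the first alkynylation and (S,S)-ProPhenol the (R)-alcohol in the second (both carbinols rank O > alkynyl > other carbon > H); I have not verified this sense, so a Mosher ester check decides, and the two ligand antipodes are exchanged if it is reversed.

In the new macrocyclisation the matched antipode of the carbene DP-IPr [trans-1,3-bis(2,6-diisopropylphenyl)-4,5-diphenyl-4,5-dihydroimidazol-2-ylidene] is the one used; one test run with each antipode settles which it is.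

**Step 1**
Reactants: 1 3-[(4-methoxybenzyl)oxy]propan-1-ol
Product: 2 3-[(4-methoxybenzyl)oxy]propanal
Conditions: TEMPO (10 mol %), PhI(OAc)2 (1.1 equiv), CH2Cl2, rt
Reagents that add atoms: none
Why: Oxoammonium (TEMPO/PhI(OAc)2) oxidation of a primary alcohol stops at the aldehyde and tolerates the PMB ether; no stereocentre is formed.

**Step 2**
Reactants: 2 3-[(4-methoxybenzyl)oxy]propanal; 3 methyl propiolate
Product: 4 methyl (4S)-4-hydroxy-6-[(4-methoxybenzyl)oxy]hex-2-ynoate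
Conditions: (R,R)-ProPhenol (20 mol %), Me2Zn (3 equiv), Ph3PO (40 mol %), toluene, 4 °C
Reagents that add atoms: none
Why: Zinc–ProPhenol catalysed asymmetric alkynylation of an aldehyde: the dinuclear zinc catalyst binds the aldehyde and the zinc acetylide of 3 and delivers the alkyne to one carbonyl face, which sets C3 as S under catalyst control.

**Step 3**
Reactants: 4 methyl (4S)-4-hydroxy-6-[(4-methoxybenzyl)oxy]hex-2-ynoate
Product: 5 methyl (4S)-6-[(4-methoxybenzyl)oxy]-4-[(triethylsilyl)oxy]hex-2-ynoate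
Conditions: TESCl, imidazole, CH2Cl2, 0 °C
Reagents that add atoms: chlorotriethylsilane (TESCl), CC[Si](Cl)(CC)CC
Why: Silylation (silyl ether formation) with TESCl/imidazole is fast at 0 °C and outruns base-induced isomerisation of the γ-hydroxy ynoate; C3 is untouched.

**Step 4**
Reactants: 5 methyl (4S)-6-[(4-methoxybenzyl)oxy]-4-[(triethylsilyl)oxy]hex-2-ynoate
Product: 6 methyl (2Z,4S)-6-[(4-methoxybenzyl)oxy]-3-methyl-4-[(triethylsilyl)oxy]hex-2-enoate
Conditions: Me2CuLi (from CuI and MeLi, 1.5 equiv), THF, −78 °C; aq NH4Cl quench at −78 °C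
Reagents that add atoms: lithium dimethylcuprate (Me2CuLi), [Li+].C[Cu-]C
Why: Syn-carbocupration (cuprate conjugate addition) of the ynoate followed by cold protonation of the α-cuprio ester places methyl and hydrogen cis, which fixes the (Z)-C4=C5 alkene with the ester cis to C3; the low temperature prevents allenolate isomerisation.

**Step 5**
Reactants: 6 methyl (2Z,4S)-6-[(4-methoxybenzyl)oxy]-3-methyl-4-[(triethylsilyl)oxy]hex-2-enoate
Product: 7 (2Z,4S)-6-[(4-methoxybenzyl)oxy]-3-methyl-4-[(triethylsilyl)oxy]hex-2-en-1-ol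
Conditions: iBu2AlH (2.5 equiv), CH2Cl2, −78 °C; aq KNaC4H4O6 (tartrate) work-up
Reagents that add atoms: none
Why: iBu2AlH reduction of the enoate gives the allylic alcohol by 1,2-hydride delivery with retention of the (Z)-alkene, and the TES and PMB ethers are inert at −78 °C.

**Step 6**
Reactants: 7 (2Z,4S)-6-[(4-methoxybenzyl)oxy]-3-methyl-4-[(triethylsilyl)oxy]hex-2-en-1-ol
Product: 8 (2Z,4S)-6-[(4-methoxybenzyl)oxy]-3-methyl-4-[(triethylsilyl)oxy]hex-2-enal
Conditions: TEMPO (10 mol %), PhI(OAc)2 (1.1 equiv), CH2Cl2, 0 °C to rt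
Reagents that add atoms: none
Why: TEMPO/PhI(OAc)2 oxidation of an allylic alcohol is known to give β,β-disubstituted (Z)-enals of the neral type without Z/E isomerisation.

**Step 7**
Reactants: 8 (2Z,4S)-6-[(4-methoxybenzyl)oxy]-3-methyl-4-[(triethylsilyl)oxy]hex-2-enal; 3 methyl propiolate
Product: 9 methyl (4R,5Z,7S)-4-hydroxy-9-[(4-methoxybenzyl)oxy]-6-methyl-7-[(triethylsilyl)oxy]non-5-en-2-ynoate
Conditions: (S,S)-ProPhenol (20 mol %), Me2Zn (3 equiv), Ph3PO (40 mol %), toluene, 4 °C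
Reagents that add atoms: none
Why: Zinc–ProPhenol catalysed asymmetric alkynylation, which works best on enals with methyl propiolate: the antipodal ligand delivers the acetylide to the opposite carbonyl face and sets C6 as R under catalyst control, the remote C3 centre having little influence.

**Step 8**
Reactants: 9 methyl (4R,5Z,7S)-4-hydroxy-9-[(4-methoxybenzyl)oxy]-6-methyl-7-[(triethylsilyl)oxy]non-5-en-2-ynoate; 10 (4-bromobut-1-yn-1-yl)trimethylsilane
Product: 13 (5R)-3-iodo-5-{(1Z,3S)-5-[(4-methoxybenzyl)oxy]-2-methyl-3-[(triethylsilyl)oxy]pent-1-en-1-yl}-4-[4-(trimethylsilyl)but-3-yn-1-yl]furan-2(5H)-one, via silylbutynylmagnesium bromide 11 (not isolated), via open-chain iodo hydroxy ester 12 (not isolated)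
Conditions: 10, Mg, THF, 40 °C (gives 11); 9 + 11 (1.0 equiv), THF, −78 °C; RCu·MgBr2 (from 11 and CuBr·SMe2, 2.5 equiv), −78 to −40 °C; I2, −78 °C; aq NH4Cl, rt
Reagents that add atoms: iodine (I2), II
Why: Syn-carbocupration of the ynoate magnesium alkoxide by the alkylcopper forms C7–C8 with copper at C11 cis to the new chain, stereoretentive iodinolysis at −78 °C gives the (E)-α-iodo enoate whose ester is cis to the C6 alkoxide, and lactonisation (transesterification) closes the butenolide without touching C6.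

**Step 9**
Reactants: 13 (5R)-3-iodo-5-{(1Z,3S)-5-[(4-methoxybenzyl)oxy]-2-methyl-3-[(triethylsilyl)oxy]pent-1-en-1-yl}-4-[4-(trimethylsilyl)but-3-yn-1-yl]furan-2(5H)-one; 14 (tributylstannyl)methanol
Product: 15 (5R)-3-(hydroxymethyl)-5-{(1Z,3S)-5-[(4-methoxybenzyl)oxy]-2-methyl-3-[(triethylsilyl)oxy]pent-1-en-1-yl}-4-[4-(trimethylsilyl)but-3-yn-1-yl]furan-2(5H)-one
Conditions: Pd2(dba)3 (5 mol %), AsPh3 (20 mol %), CuI (10 mol %), NMP, 60 °C
Reagents that add atoms: none
Why: Stille cross-coupling: oxidative addition of zerovalent palladium into the activated α-iodo enoate and selective transfer of the α-oxygenated CH2OH group from tin install C13 under neutral conditions that do not epimerise C6.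

**Step 10**
Reactants: 15 (5R)-3-(hydroxymethyl)-5-{(1Z,3S)-5-[(4-methoxybenzyl)oxy]-2-methyl-3-[(triethylsilyl)oxy]pent-1-en-1-yl}-4-[4-(trimethylsilyl)but-3-yn-1-yl]furan-2(5H)-one
Product: 16 (5R)-3-({[tert-butyl(diphenyl)silyl]oxy}methyl)-5-{(1Z,3S)-5-[(4-methoxybenzyl)oxy]-2-methyl-3-[(triethylsilyl)oxy]pent-1-en-1-yl}-4-[4-(trimethylsilyl)but-3-yn-1-yl]furan-2(5H)-one
Conditions: TBDPSCl, imidazole, CH2Cl2, rt
Reagents that add atoms: tert-butyl(chloro)diphenylsilane (TBDPSCl), CC(C)(C)[Si](Cl)(c1ccccc1)c1ccccc1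
Why: Silylation of the primary allylic alcohol with TBDPSCl/imidazole gives an ether that survives DDQ, the oxidation, the nickel catalysis and mild acid.

**Step 11**
Reactants: 16 (5R)-3-({[tert-butyl(diphenyl)silyl]oxy}methyl)-5-{(1Z,3S)-5-[(4-methoxybenzyl)oxy]-2-methyl-3-[(triethylsilyl)oxy]pent-1-en-1-yl}-4-[4-(trimethylsilyl)but-3-yn-1-yl]furan-2(5H)-one
Product: 17 (5R)-3-({[tert-butyl(diphenyl)silyl]oxy}methyl)-5-{(1Z,3S)-5-hydroxy-2-methyl-3-[(triethylsilyl)oxy]pent-1-en-1-yl}-4-[4-(trimethylsilyl)but-3-yn-1-yl]furan-2(5H)-one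
Conditions: DDQ (1.3 equiv), CH2Cl2/pH 7 phosphate buffer, 0 °C
Reagents that add atoms: none
Why: Oxidative PMB ether cleavage by DDQ (hydride abstraction from the electron-rich benzylic position, then hydrolysis) is selective over the silyl ethers and the alkenes under buffered conditions.

**Step 12**
Reactants: 17 (5R)-3-({[tert-butyl(diphenyl)silyl]oxy}methyl)-5-{(1Z,3S)-5-hydroxy-2-methyl-3-[(triethylsilyl)oxy]pent-1-en-1-yl}-4-[4-(trimethylsilyl)but-3-yn-1-yl]furan-2(5H)-one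
Product: 18 (5R)-4-(but-3-yn-1-yl)-3-({[tert-butyl(diphenyl)silyl]oxy}methyl)-5-{(1Z,3S)-5-hydroxy-2-methyl-3-[(triethylsilyl)oxy]pent-1-en-1-yl}furan-2(5H)-one
Conditions: AgNO3 (20 mol %), CH2Cl2/MeOH/H2O, rt
Reagents that add atoms: none
Why: AgNO3-catalysed protodesilylation of the C(sp)–SiMe3 bond via the silver acetylide is selective over O-silyl ethers and avoids basic conditions that could epimerise C6 or open the lactone.

**Step 13**
Reactants: 18 (5R)-4-(but-3-yn-1-yl)-3-({[tert-butyl(diphenyl)silyl]oxy}methyl)-5-{(1Z,3S)-5-hydroxy-2-methyl-3-[(triethylsilyl)oxy]pent-1-en-1-yl}furan-2(5H)-one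
Product: 19 (5R)-4-(but-3-yn-1-yl)-3-({[tert-butyl(diphenyl)silyl]oxy}methyl)-5-{(1Z,3S)-2-methyl-5-oxo-3-[(triethylsilyl)oxy]pent-1-en-1-yl}furan-2(5H)-one
Conditions: TEMPO (20 mol %), PhI(OAc)2 (1.2 equiv), CH2Cl2, rt; used at once
Reagents that add atoms: none
Why: TEMPO/PhI(OAc)2 oxidation gives the β-silyloxy aldehyde under near-neutral conditions, which avoids β-elimination, and the terminal alkyne and butenolide are inert.

**Step 14**
Reactants: 19 (5R)-4-(but-3-yn-1-yl)-3-({[tert-butyl(diphenyl)silyl]oxy}methyl)-5-{(1Z,3S)-2-methyl-5-oxo-3-[(triethylsilyl)oxy]pent-1-en-1-yl}furan-2(5H)-one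
Product: 20 (7S,9S,10Z,11aR)-3-({[tert-butyl(diphenyl)silyl]oxy}methyl)-10-methyl-6-methylidene-7,9-bis[(triethylsilyl)oxy]-4,5,6,7,8,9-hexahydrocyclodeca[b]furan-2(11aH)-one
Conditions: Ni(cod)2 (25 mol %), DP-IPr·HBF4 (25 mol %, matched antipode), KOtBu (25 mol %), Et3SiH (5 equiv), toluene, 0.002 M, syringe-pump addition of 19 over 6 h, rt
Reagents that add atoms: triethylsilane (Et3SiH), CC[SiH](CC)CC
Why: Proposed new method: zerovalent nickel bound to the very bulky carbene should undergo oxidative cyclisation of the tethered aldehyde and terminal alkyne with the C–C bond forming at the internal alkyne carbon C10 (the ligand pushes the tether away from nickel, so nickel sits on the terminal carbon C14), giving an exo-alkylidene oxanickelacyclopentene whose Ni–O bond is cleaved by Et3SiH (σ-bond metathesis) and whose Ni–C bond then undergoes C–H reductive elimination to leave the C10=C14 methylidene and the C1–OSiEt3 ether; C10 is expected to add to the Re face of the aldehyde (C1 S, anti to the C3 silyloxy group) because the forming ring folds about the (Z)-alkene and the planar butenolide with C3–OTES pseudo-equatorial and the aldehyde oxygen on the ring periphery, the single ligand antipode reinforcing this bias; the closest known chemistry is the nickel/N-heterocyclic carbene/silane reductive coupling of aldehydes and alkynes and its exo-selective macrocyclisation of terminal ynals to large-ring lactones, which to my knowledge has not been shown for a ten-membered carbocycle or with ligand-reinforced diastereocontrol.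

**Step 15**
Reactants: 20 (7S,9S,10Z,11aR)-3-({[tert-butyl(diphenyl)silyl]oxy}methyl)-10-methyl-6-methylidene-7,9-bis[(triethylsilyl)oxy]-4,5,6,7,8,9-hexahydrocyclodeca[b]furan-2(11aH)-one
Product: 21 (7S,9S,10Z,11aR)-3-({[tert-butyl(diphenyl)silyl]oxy}methyl)-7,9-dihydroxy-10-methyl-6-methylidene-4,5,6,7,8,9-hexahydrocyclodeca[b]furan-2(11aH)-one
Conditions: PPTS (20 mol %), MeOH/CH2Cl2, 0 °C
Reagents that add atoms: none
Why: Acid-catalysed methanolysis of silyl ethers removes both secondary TES groups while the far more acid-stable primary TBDPS ether is kept, and no stereocentre is affected.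

**Step 16**
Reactants: 21 (7S,9S,10Z,11aR)-3-({[tert-butyl(diphenyl)silyl]oxy}methyl)-7,9-dihydroxy-10-methyl-6-methylidene-4,5,6,7,8,9-hexahydrocyclodeca[b]furan-2(11aH)-one
Product: 22 (7S,9S,10Z,11aR)-3-({[tert-butyl(diphenyl)silyl]oxy}methyl)-10-methyl-6-methylidene-2-oxo-2,4,5,6,7,8,9,11a-octahydrocyclodeca[b]furan-7,9-diyl diacetate
Conditions: Ac2O, pyridine, DMAP (10 mol %), CH2Cl2, 0 °C to rt
Reagents that add atoms: acetic anhydride (Ac2O), CC(=O)OC(C)=O
Why: DMAP-catalysed acylation esterifies both secondary allylic alcohols with retention at C1 and C3, and pyridine is too weak a base to epimerise C6.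

**Step 17**
Reactants: 22 (7S,9S,10Z,11aR)-3-({[tert-butyl(diphenyl)silyl]oxy}methyl)-10-methyl-6-methylidene-2-oxo-2,4,5,6,7,8,9,11a-octahydrocyclodeca[b]furan-7,9-diyl diacetate
Product: 23 (7S,9S,10Z,11aR)-3-(hydroxymethyl)-10-methyl-6-methylidene-2-oxo-2,4,5,6,7,8,9,11a-octahydrocyclodeca[b]furan-7,9-diyl diacetate
Conditions: HF·pyridine, pyridine, THF, 0 °C to rt
Reagents that add atoms: none
Why: Fluoride-mediated Si–O cleavage with buffered HF·pyridine frees the C13 alcohol under non-basic conditions, so the acetates neither migrate nor hydrolyse and C6 is not epimerised.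

**Compound list**
1 | 3-[(4-methoxybenzyl)oxy]propan-1-ol | OCCCOCc1ccc(OC)cc1 | starting material
2 | 3-[(4-methoxybenzyl)oxy]propanal | O=CCCOCc1ccc(OC)cc1 | intermediate
3 | methyl propiolate | C#CC(=O)OC | starting material
4 | methyl (4S)-4-hydroxy-6-[(4-methoxybenzyl)oxy]hex-2-ynoate | COC(=O)C#C[C@@H](O)CCOCc1ccc(OC)cc1 | intermediate
5 | methyl (4S)-6-[(4-methoxybenzyl)oxy]-4-[(triethylsilyl)oxy]hex-2-ynoate | COC(=O)C#C[C@@H](O[Si](CC)(CC)CC)CCOCc1ccc(OC)cc1 | intermediate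
6 | methyl (2Z,4S)-6-[(4-methoxybenzyl)oxy]-3-methyl-4-[(triethylsilyl)oxy]hex-2-enoate | COC(=O)/C=C(/C)[C@@H](O[Si](CC)(CC)CC)CCOCc1ccc(OC)cc1 | intermediate
7 | (2Z,4S)-6-[(4-methoxybenzyl)oxy]-3-methyl-4-[(triethylsilyl)oxy]hex-2-en-1-ol | OC/C=C(/C)[C@@H](O[Si](CC)(CC)CC)CCOCc1ccc(OC)cc1 | intermediate
8 | (2Z,4S)-6-[(4-methoxybenzyl)oxy]-3-methyl-4-[(triethylsilyl)oxy]hex-2-enal | O=C/C=C(/C)[C@@H](O[Si](CC)(CC)CC)CCOCc1ccc(OC)cc1 | intermediate
9 | methyl (4R,5Z,7S)-4-hydroxy-9-[(4-methoxybenzyl)oxy]-6-methyl-7-[(triethylsilyl)oxy]non-5-en-2-ynoate | COC(=O)C#C[C@H](O)/C=C(/C)[C@@H](O[Si](CC)(CC)CC)CCOCc1ccc(OC)cc1 | intermediate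
10 | (4-bromobut-1-yn-1-yl)trimethylsilane | C[Si](C)(C)C#CCCBr | starting material
11 | [4-(trimethylsilyl)but-3-yn-1-yl]magnesium bromide | C[Si](C)(C)C#CCC[Mg]Br | intermediate
12 | methyl (2E,4R,5Z,7S)-4-hydroxy-2-iodo-9-[(4-methoxybenzyl)oxy]-6-methyl-7-[(triethylsilyl)oxy]-3-[4-(trimethylsilyl)but-3-yn-1-yl]nona-2,5-dienoate | COC(=O)/C(I)=C(CCC#C[Si](C)(C)C)\[C@H](O)/C=C(/C)[C@@H](O[Si](CC)(CC)CC)CCOCc1ccc(OC)cc1 | intermediate
13 | (5R)-3-iodo-5-{(1Z,3S)-5-[(4-methoxybenzyl)oxy]-2-methyl-3-[(triethylsilyl)oxy]pent-1-en-1-yl}-4-[4-(trimethylsilyl)but-3-yn-1-yl]furan-2(5H)-one | O=C1O[C@H](/C=C(/C)[C@@H](O[Si](CC)(CC)CC)CCOCc2ccc(OC)cc2)C(CCC#C[Si](C)(C)C)=C1I | intermediate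
14 | (tributylstannyl)methanol | CCCC[Sn](CCCC)(CCCC)CO | starting material
15 | (5R)-3-(hydroxymethyl)-5-{(1Z,3S)-5-[(4-methoxybenzyl)oxy]-2-methyl-3-[(triethylsilyl)oxy]pent-1-en-1-yl}-4-[4-(trimethylsilyl)but-3-yn-1-yl]furan-2(5H)-one | O=C1O[C@H](/C=C(/C)[C@@H](O[Si](CC)(CC)CC)CCOCc2ccc(OC)cc2)C(CCC#C[Si](C)(C)C)=C1CO | intermediate
16 | (5R)-3-({[tert-butyl(diphenyl)silyl]oxy}methyl)-5-{(1Z,3S)-5-[(4-methoxybenzyl)oxy]-2-methyl-3-[(triethylsilyl)oxy]pent-1-en-1-yl}-4-[4-(trimethylsilyl)but-3-yn-1-yl]furan-2(5H)-one | O=C1O[C@H](/C=C(/C)[C@@H](O[Si](CC)(CC)CC)CCOCc2ccc(OC)cc2)C(CCC#C[Si](C)(C)C)=C1CO[Si](c3ccccc3)(c3ccccc3)C(C)(C)C | intermediate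
17 | (5R)-3-({[tert-butyl(diphenyl)silyl]oxy}methyl)-5-{(1Z,3S)-5-hydroxy-2-methyl-3-[(triethylsilyl)oxy]pent-1-en-1-yl}-4-[4-(trimethylsilyl)but-3-yn-1-yl]furan-2(5H)-one | O=C1O[C@H](/C=C(/C)[C@@H](O[Si](CC)(CC)CC)CCO)C(CCC#C[Si](C)(C)C)=C1CO[Si](c3ccccc3)(c3ccccc3)C(C)(C)C | intermediate
18 | (5R)-4-(but-3-yn-1-yl)-3-({[tert-butyl(diphenyl)silyl]oxy}methyl)-5-{(1Z,3S)-5-hydroxy-2-methyl-3-[(triethylsilyl)oxy]pent-1-en-1-yl}furan-2(5H)-one | O=C1O[C@H](/C=C(/C)[C@@H](O[Si](CC)(CC)CC)CCO)C(CCC#C)=C1CO[Si](c3ccccc3)(c3ccccc3)C(C)(C)C | intermediate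
19 | (5R)-4-(but-3-yn-1-yl)-3-({[tert-butyl(diphenyl)silyl]oxy}methyl)-5-{(1Z,3S)-2-methyl-5-oxo-3-[(triethylsilyl)oxy]pent-1-en-1-yl}furan-2(5H)-one | O=C1O[C@H](/C=C(/C)[C@@H](O[Si](CC)(CC)CC)CC=O)C(CCC#C)=C1CO[Si](c3ccccc3)(c3ccccc3)C(C)(C)C | intermediate
20 | (7S,9S,10Z,11aR)-3-({[tert-butyl(diphenyl)silyl]oxy}methyl)-10-methyl-6-methylidene-7,9-bis[(triethylsilyl)oxy]-4,5,6,7,8,9-hexahydrocyclodeca[b]furan-2(11aH)-one | C=C1CCC2=C(CO[Si](c3ccccc3)(c3ccccc3)C(C)(C)C)C(=O)O[C@@H]2/C=C(/C)[C@@H](O[Si](CC)(CC)CC)C[C@@H]1O[Si](CC)(CC)CC | intermediate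
21 | (7S,9S,10Z,11aR)-3-({[tert-butyl(diphenyl)silyl]oxy}methyl)-7,9-dihydroxy-10-methyl-6-methylidene-4,5,6,7,8,9-hexahydrocyclodeca[b]furan-2(11aH)-one | C=C1CCC2=C(CO[Si](c3ccccc3)(c3ccccc3)C(C)(C)C)C(=O)O[C@@H]2/C=C(/C)[C@@H](O)C[C@@H]1O | intermediate
22 | (7S,9S,10Z,11aR)-3-({[tert-butyl(diphenyl)silyl]oxy}methyl)-10-methyl-6-methylidene-2-oxo-2,4,5,6,7,8,9,11a-octahydrocyclodeca[b]furan-7,9-diyl diacetate | C=C1CCC2=C(CO[Si](c3ccccc3)(c3ccccc3)C(C)(C)C)C(=O)O[C@@H]2/C=C(/C)[C@@H](OC(C)=O)C[C@@H]1OC(C)=O | intermediate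
23 | (7S,9S,10Z,11aR)-3-(hydroxymethyl)-10-methyl-6-methylidene-2-oxo-2,4,5,6,7,8,9,11a-octahydrocyclodeca[b]furan-7,9-diyl diacetate | C=C1CCC2=C(CO)C(=O)O[C@@H]2/C=C(/C)[C@@H](OC(C)=O)C[C@@H]1OC(C)=O | target

**Totals and risk**
Total step count: 17. Longest linear sequence: 17 steps (1 to 23); compounds 3, 10 and 14 are bought.

The three steps most likely to fail are 14, 8 and 7.

Step 14 (new macrocyclisation) may fail through competing endo closure, alkyne oligomerisation, ionisation of the allylic lactone by zerovalent nickel, or the wrong C1 epimer. Its fallback uses known chemistry only, sets out from 18 and comes back at 21. Markovnikov iodoboration of the alkyne with B-iodo-9-BBN (2,6-di-tert-butyl-4-methylpyridine, CH2Cl2/pentane, −20 °C) and protonolysis with AcOH gives the 2-iodoalkene alcohol F1. TEMPO/PhI(OAc)2 oxidation gives the iodo aldehyde F2. A Nozaki–Hiyama–Kishi macrocyclisation (CrCl2, catalytic NiCl2, DMSO/THF, high dilution) closes C1–C10 to the macrocyclic allylic alcohol F3 as either C1 epimer. Whatever the ratio, Dess–Martin oxidation gives the α-methylidene ketone F4, buffered HF·pyridine removes the C3 TES group to give the β-hydroxy enone F5, and hydroxyl-directed reduction with Me4NBH(OAc)3 (MeCN/AcOH, −30 °C) gives the anti-diol 21.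

Step 8 (three-component carbocupration, iodination, lactonisation) may fail through loss of alkene geometry before the iodine trap or through a poor trap. Its fallback sets out from 9 and comes back at 15, bypassing 13 and the palladium step. The same alkoxide/organocopper addition is run, but the α-cuprio ester is alkylated at −78 °C with 2-(iodomethyl)-4,4,5,5-tetramethyl-1,3,2-dioxaborolane in the presence of HMPA. This is a known stereoretentive trap for ynoate carbocupration adducts and gives, after lactonisation, the α-(borylmethyl)butenolide F6. Oxidation of the C–B bond (NaBO3·4H2O, THF/H2O, rt) then gives 15, so C13 arrives by C-alkylation and boron oxidation instead of iodination and Stille coupling.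

Step 7 (asymmetric alkynylation of a hindered (Z)-enal) may give low conversion or low selectivity. Its fallback sets out from 8 and comes back at 9, replacing catalyst control by reagent control. Addition of lithium methyl propiolate (from 3 and LiN(SiMe3)2, THF, −78 °C) gives the epimeric propargylic alcohols F7. MnO2 oxidation gives the ynone F8. Midland reduction with (R)-Alpine-Borane (from (+)-α-pinene), in which the alkyne is the small group, then gives the (4R)-alcohol 9.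

**Further compounds**
F1 | step 14 | (5R)-3-({[tert-butyl(diphenyl)silyl]oxy}methyl)-5-{(1Z,3S)-5-hydroxy-2-methyl-3-[(triethylsilyl)oxy]pent-1-en-1-yl}-4-(3-iodobut-3-en-1-yl)furan-2(5H)-one | O=C1O[C@H](/C=C(/C)[C@@H](O[Si](CC)(CC)CC)CCO)C(CCC(I)=C)=C1CO[Si](c3ccccc3)(c3ccccc3)C(C)(C)C
F2 | step 14 | (5R)-3-({[tert-butyl(diphenyl)silyl]oxy}methyl)-4-(3-iodobut-3-en-1-yl)-5-{(1Z,3S)-2-methyl-5-oxo-3-[(triethylsilyl)oxy]pent-1-en-1-yl}furan-2(5H)-one | O=C1O[C@H](/C=C(/C)[C@@H](O[Si](CC)(CC)CC)CC=O)C(CCC(I)=C)=C1CO[Si](c3ccccc3)(c3ccccc3)C(C)(C)C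
F3 | step 14 | (9S,10Z,11aR)-3-({[tert-butyl(diphenyl)silyl]oxy}methyl)-7-hydroxy-10-methyl-6-methylidene-9-[(triethylsilyl)oxy]-4,5,6,7,8,9-hexahydrocyclodeca[b]furan-2(11aH)-one (C7 epimers) | C=C1CCC2=C(CO[Si](c3ccccc3)(c3ccccc3)C(C)(C)C)C(=O)O[C@@H]2/C=C(/C)[C@@H](O[Si](CC)(CC)CC)CC1O
F4 | step 14 | (9S,10Z,11aR)-3-({[tert-butyl(diphenyl)silyl]oxy}methyl)-10-methyl-6-methylidene-9-[(triethylsilyl)oxy]-5,6,8,9-tetrahydrocyclodeca[b]furan-2,7(4H,11aH)-dione | C=C1CCC2=C(CO[Si](c3ccccc3)(c3ccccc3)C(C)(C)C)C(=O)O[C@@H]2/C=C(/C)[C@@H](O[Si](CC)(CC)CC)CC1=O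
F5 | step 14 | (9S,10Z,11aR)-3-({[tert-butyl(diphenyl)silyl]oxy}methyl)-9-hydroxy-10-methyl-6-methylidene-5,6,8,9-tetrahydrocyclodeca[b]furan-2,7(4H,11aH)-dione | C=C1CCC2=C(CO[Si](c3ccccc3)(c3ccccc3)C(C)(C)C)C(=O)O[C@@H]2/C=C(/C)[C@@H](O)CC1=O
F6 | step 8 | (5R)-5-{(1Z,3S)-5-[(4-methoxybenzyl)oxy]-2-methyl-3-[(triethylsilyl)oxy]pent-1-en-1-yl}-3-[(4,4,5,5-tetramethyl-1,3,2-dioxaborolan-2-yl)methyl]-4-[4-(trimethylsilyl)but-3-yn-1-yl]furan-2(5H)-one | O=C1O[C@H](/C=C(/C)[C@@H](O[Si](CC)(CC)CC)CCOCc2ccc(OC)cc2)C(CCC#C[Si](C)(C)C)=C1CB4OC(C)(C)C(C)(C)O4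
F7 | step 7 | methyl (5Z,7S)-4-hydroxy-9-[(4-methoxybenzyl)oxy]-6-methyl-7-[(triethylsilyl)oxy]non-5-en-2-ynoate (C4 epimers) | COC(=O)C#CC(O)/C=C(/C)[C@@H](O[Si](CC)(CC)CC)CCOCc1ccc(OC)cc1
F8 | step 7 | methyl (5Z,7S)-9-[(4-methoxybenzyl)oxy]-6-methyl-4-oxo-7-[(triethylsilyl)oxy]non-5-en-2-ynoate | COC(=O)C#CC(=O)/C=C(/C)[C@@H](O[Si](CC)(CC)CC)CCOCc1ccc(OC)cc1
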